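**Plan**

- Ring numbering: C1 (ester carbinol), C2(iPr)=C3, C4=C5(Me), C6–C8, C9 (Me, OH), C10. In the open-chain intermediates, ring atoms C10, C1, C2 … C9 are chain atoms C1, C2, C3 … C10.
- Retrosynthesis cuts the aryl ester C–O bond, then the C9–C10 bond (aldol retron with C1 as ketone), then the diene σ-bond C3–C4 (alkenyl–alkenyl coupling), then C2–isopropyl and C5–methyl (alkyne carbometalations).
- Forward: two alkynols give a Z-alkenyl iodide and an E-alkenylalane; Negishi coupling joins the chain at C3–C4; C10 is armed with a pivalate; both carbinols are oxidised cold; the ten-membered ring closes between C10 and C9 by a samarium Reformatsky-type aldol; reduction, esterification and deprotection follow.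
- Enabling feature: the oxygens on C1 and C9 are 1,3-related across C10. With C1 as a ketone, C10 is its only enolisable neighbour because C2 is an alkene carbon, and the cis C2=C3 bond of the planar C2–C5 diene folds C10 back onto C9.
- Stereochemistry: Z at C2=C3 from chelate-directed anti-carbomagnesiation; E at C4=C5 from syn-carboalumination. C9 forms as a racemate in the ring closure. (R)-CBS reduction sets C1 = S under reagent control and turns the C9 enantiomers into separable diastereomers; the syn (1S,9S) isomer is kept.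

Key step: step 5

Assumption: but-3-yne-1,2-diol and hept-6-yn-2-ol are bought as racemates, which is harmless because both of their carbinol centres become ketones in step 4.

Step 1
Reactants: 1 but-3-yne-1,2-diol
Product: 3 (3Z)-4-iodo-3-(propan-2-yl)but-3-ene-1,2-diol, via oxamagnesole chelate 2 (not isolated)
Conditions: iPrMgCl (4 equiv), CuI (10 mol%), THF, 0 to 23 °C; then I2, −40 to 0 °C
Reagents that add atoms: isopropylmagnesium chloride CC(C)[Mg]Cl; iodine II
Why: Copper-catalysed anti-carbomagnesiation of a propargylic alkoxide (Duboudin-type addition) should deliver isopropyl to the internal alkyne carbon and magnesium to the terminal one inside the five-membered chelate 2, so that iodinolysis with retention gives the iodide cis to the carbinol carbon (the future Z C2=C3 bond); no stereocentre of the target is set.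

Step 2
Reactants: 4 hept-6-yn-2-ol; 3 (3Z)-4-iodo-3-(propan-2-yl)but-3-ene-1,2-diol
Product: 6 (3Z,5E)-6-methyl-3-(propan-2-yl)undeca-3,5-diene-1,2,10-triol, via alkenylalane 5 (not isolated)
Conditions: AlMe3 (6 equiv), Cp2ZrCl2 (25 mol%), CH2Cl2, 0 to 23 °C; then 3, ZnCl2 (30 mol%), Pd(PPh3)4 (5 mol%), THF, 23 °C
Reagents that add atoms: trimethylaluminium C[Al](C)C
Why: Zirconium-catalysed syn-carboalumination (Negishi) puts methyl and aluminium cis on the alkyne to give 5, and the palladium-catalysed alkenyl–alkenyl Negishi coupling with ZnCl2 as co-catalyst should join C3 to C4 with retention at both partners, the three hydroxyl groups being carried as aluminium alkoxides; the E geometry of C4=C5 is fixed here and no stereocentre of the target is set.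

Step 3
Reactants: 6 (3Z,5E)-6-methyl-3-(propan-2-yl)undeca-3,5-diene-1,2,10-triol
Product: 7 (3Z,5E)-2,10-dihydroxy-6-methyl-3-(propan-2-yl)undeca-3,5-dien-1-yl 2,2-dimethylpropanoate
Conditions: PivCl (1.05 equiv), pyridine, CH2Cl2, −20 °C
Reagents that add atoms: pivaloyl chloride CC(C)(C)C(Cl)=O
Why: Acylation with the bulky pivaloyl chloride at low temperature is selective for the primary hydroxyl (chemoselective esterification) and places on the future C10 the carboxylate leaving group that SmI2 expels in step 5.

Step 4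
Reactants: 7 (3Z,5E)-2,10-dihydroxy-6-methyl-3-(propan-2-yl)undeca-3,5-dien-1-yl 2,2-dimethylpropanoate
Product: 8 (3Z,5E)-6-methyl-2,10-dioxo-3-(propan-2-yl)undeca-3,5-dien-1-yl 2,2-dimethylpropanoate
Conditions: (COCl)2, DMSO, CH2Cl2, −78 °C; Et3N, −78 to −45 °C; cold pH 7 work-up, solution kept below −20 °C and used at once
Reagents that add atoms: none
Why: Swern oxidation should convert both secondary alcohols into ketones at −78 °C without touching the ester or the diene, and the cold hand-over matters because a cis-dienone with a disubstituted terminal alkene carbon can close to a 2H-pyran near room temperature by 6π-oxa-electrocyclisation, which would scramble the C4=C5 geometry on reopening.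

Step 5
Reactants: 8 (3Z,5E)-6-methyl-2,10-dioxo-3-(propan-2-yl)undeca-3,5-dien-1-yl 2,2-dimethylpropanoate
Product: 10 racemic (2Z,4E)-9-hydroxy-5,9-dimethyl-2-(propan-2-yl)cyclodeca-2,4-dien-1-one, via samarium enolate 9 (not isolated)
Conditions: SmI2 (2.2 equiv), THF, −78 °C, slow addition of 8 (final 0.002 M); pH 7 buffer at −78 °C
Reagents that add atoms: none
Why: Two single-electron transfers from SmI2 to the acyloxy ketone of 8 expel pivalate and leave the trivalent samarium enolate 9, a cross-conjugated dienolate that is nucleophilic only at ring C10, and the oxophilic samarium then binds the C9 ketone so that C–C bond formation runs through a chair-like six-membered metal-bridged array set inside the forming ring. The closest known reaction type is the samarium Reformatsky-type aldol cyclisation of α-hetero-substituted ketones onto carbonyl groups, which is used for medium rings. The ten-membered carbocycle closes in the 10-(enolendo)-exo-trig mode by forming the C9–C10 bond. The new carbinol centre C9 is formed without facial control, because neither 8 nor the reagent is chiral, so 10 is a racemate whose C9 configuration is sorted in step 7. The step needs the enolate to form only beside the dienyl ketone and not at the methyl ketone, whose enolates would close six-membered rings by Michael addition to C3, and this is secured by generating it reductively at the only carbon that carries a leaving group, while cyclisation over oligomerisation is favoured by high dilution, by the samarium template and by the cis C2=C3 bond, which folds C10 back toward C9. The diene geometry should be kept because no alkene carbon takes part in the enolate and the temperature stays at −78 °C, where neither retro-aldol opening nor oxa-electrocyclisation of the cis-dienone is expected.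

Step 6
Reactants: 10 racemic (2Z,4E)-9-hydroxy-5,9-dimethyl-2-(propan-2-yl)cyclodeca-2,4-dien-1-one
Product: 11 racemic (2Z,4E)-5,9-dimethyl-2-(propan-2-yl)-9-(trimethylsilyloxy)cyclodeca-2,4-dien-1-one
Conditions: TMSOTf, 2,6-lutidine, CH2Cl2, −78 °C
Reagents that add atoms: trimethylsilyl trifluoromethanesulfonate C[Si](C)(C)OS(=O)(=O)C(F)(F)F
Why: Silylation of the tertiary aldol hydroxyl with a silyl triflate and a hindered base (silyl ether formation) should shut off retro-aldol opening and hydroxyl-directed hydride delivery before the reagent-controlled reduction; no stereocentre changes.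

Step 7
Reactants: 11 racemic (2Z,4E)-5,9-dimethyl-2-(propan-2-yl)-9-(trimethylsilyloxy)cyclodeca-2,4-dien-1-one
Product: 12 (1S,2Z,4E,9S)-5,9-dimethyl-2-(propan-2-yl)-9-(trimethylsilyloxy)cyclodeca-2,4-dien-1-ol
Conditions: (R)-2-methyl-CBS-oxazaborolidine [(3aR)-1-methyl-3,3-diphenyltetrahydro-1H,3H-pyrrolo[1,2-c][1,3,2]oxazaborole] (0.5 equiv), catecholborane, toluene, −78 to −40 °C; MeOH quench; chromatography
Reagents that add atoms: none
Why: Corey–Bakshi–Shibata reduction: the (R)-oxazaborolidine–catecholborane complex should deliver hydride to the ketone face that places the alkenyl carbon C2 in the large-group position, giving 1S in both enantiomers of 11, so that the 9S enantiomer gives the syn alcohol 12 and the 9R enantiomer gives the anti (1S,9R) diastereomer, which is separated by chromatography.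

Step 8
Reactants: 12 (1S,2Z,4E,9S)-5,9-dimethyl-2-(propan-2-yl)-9-(trimethylsilyloxy)cyclodeca-2,4-dien-1-ol; 13 4-acetoxybenzoyl chloride
Product: 14 (1S,2Z,4E,9S)-5,9-dimethyl-2-(propan-2-yl)-9-(trimethylsilyloxy)cyclodeca-2,4-dien-1-yl 4-acetoxybenzoate
Conditions: Et3N, 4-(dimethylamino)pyridine (10 mol%), CH2Cl2, 0 °C
Reagents that add atoms: none
Why: Acylation of the only free hydroxyl by the acid chloride under nucleophilic catalysis (DMAP-catalysed esterification) forms the C1 ester with retention, since the C1–O bond is not broken, while the tertiary silyl ether is inert.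

Step 9
Reactants: 14 (1S,2Z,4E,9S)-5,9-dimethyl-2-(propan-2-yl)-9-(trimethylsilyloxy)cyclodeca-2,4-dien-1-yl 4-acetoxybenzoate
Product: 15 (1S,2Z,4E,9S)-9-hydroxy-5,9-dimethyl-2-(propan-2-yl)cyclodeca-2,4-dien-1-yl 4-hydroxybenzoate
Conditions: K2CO3 (1.2 equiv), MeOH, 0 °C; aq. NH4Cl
Reagents that add atoms: none
Why: Carbonate-mediated methanolysis (transesterification) should cleave the phenyl acetate and the trimethylsilyl ether, while the phenoxide that forms deactivates the benzoate carbonyl toward methoxide so that the hindered secondary ester stays; no stereocentre is touched.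

**Compound list**

1 | but-3-yne-1,2-diol (racemic) | OCC(O)C#C | starting material
2 | chelated alkenylmagnesium alkoxide, a 2,5-dihydro-1,2-oxamagnesole carrying a chloromagnesium alkoxide side chain | Cl[Mg]OCC1O[Mg]C=C1C(C)C | intermediate
3 | (3Z)-4-iodo-3-(propan-2-yl)but-3-ene-1,2-diol (racemic) | OCC(O)/C(=C\I)C(C)C | intermediate
4 | hept-6-yn-2-ol (racemic) | CC(O)CCCC#C | starting material
5 | [(1E)-6-(dimethylalumanyloxy)-2-methylhept-1-en-1-yl]dimethylalane | C/C(=C\[Al](C)C)CCCC(C)O[Al](C)C | intermediate
6 | (3Z,5E)-6-methyl-3-(propan-2-yl)undeca-3,5-diene-1,2,10-triol (diastereomer mixture at C2 and C10) | C/C(=C\C=C(\C(C)C)C(O)CO)CCCC(C)O | intermediate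
7 | (3Z,5E)-2,10-dihydroxy-6-methyl-3-(propan-2-yl)undeca-3,5-dien-1-yl 2,2-dimethylpropanoate (diastereomer mixture) | C/C(=C\C=C(\C(C)C)C(O)COC(=O)C(C)(C)C)CCCC(C)O | intermediate
8 | (3Z,5E)-6-methyl-2,10-dioxo-3-(propan-2-yl)undeca-3,5-dien-1-yl 2,2-dimethylpropanoate | C/C(=C\C=C(\C(C)C)C(=O)COC(=O)C(C)(C)C)CCCC(C)=O | intermediate
9 | diiodosamarium enolate (trivalent samarium) formed from 8 by loss of pivalate | C/C(=C\C=C(\C(C)C)C(=C)O[Sm](I)I)CCCC(C)=O | intermediate
10 | (2Z,4E)-9-hydroxy-5,9-dimethyl-2-(propan-2-yl)cyclodeca-2,4-dien-1-one (racemic) | C/C1=C\C=C(\C(C)C)C(=O)CC(C)(O)CCC1 | intermediate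
11 | (2Z,4E)-5,9-dimethyl-2-(propan-2-yl)-9-(trimethylsilyloxy)cyclodeca-2,4-dien-1-one (racemic) | C/C1=C\C=C(\C(C)C)C(=O)CC(C)(O[Si](C)(C)C)CCC1 | intermediate
12 | (1S,2Z,4E,9S)-5,9-dimethyl-2-(propan-2-yl)-9-(trimethylsilyloxy)cyclodeca-2,4-dien-1-ol | C/C1=C\C=C(\C(C)C)[C@@H](O)C[C@@](C)(O[Si](C)(C)C)CCC1 | intermediate
13 | 4-acetoxybenzoyl chloride | CC(=O)Oc1ccc(cc1)C(Cl)=O | starting material
14 | (1S,2Z,4E,9S)-5,9-dimethyl-2-(propan-2-yl)-9-(trimethylsilyloxy)cyclodeca-2,4-dien-1-yl 4-acetoxybenzoate | C/C1=C\C=C(\C(C)C)[C@@H](OC(=O)c2ccc(OC(C)=O)cc2)C[C@@](C)(O[Si](C)(C)C)CCC1 | intermediate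
15 | (1S,2Z,4E,9S)-9-hydroxy-5,9-dimethyl-2-(propan-2-yl)cyclodeca-2,4-dien-1-yl 4-hydroxybenzoate | C/C1=C\C=C(\C(C)C)[C@@H](OC(=O)c2ccc(O)cc2)C[C@@](C)(O)CCC1 | target

**Totals**

Total step count: 9. Longest linear sequence: 9 steps (1 to 15).

**Three steps most likely to fail**

1. Step 5 (key step).
- What may go wrong: the cis-dienone 8 may electrocyclise to a 2H-pyran during the cold hand-over; the samarium enolate may be protonated before it reaches the ketone; intermolecular aldol addition may compete; the strained ring may reopen by retro-aldol reaction.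
- Fallback (sets out from 4, returns at 11): the C9–C10 bond is made between two fragments and the ring is closed at the diene instead. Carboalumination of 4 as in step 2 followed by I2 should give (6E)-7-iodo-6-methylhept-6-en-2-ol F1, and Dess–Martin oxidation its ketone (6E)-7-iodo-6-methylhept-6-en-2-one F2. Commercial but-3-yn-2-ol is taken through the chemistry of step 1 to (3Z)-4-iodo-3-(propan-2-yl)but-3-en-2-ol F3 and oxidised with MnO2 to (3Z)-4-iodo-3-(propan-2-yl)but-3-en-2-one F4, an iodo-enone without a diene, which cannot electrocyclise. The lithium enolate of F4 (LiN(iPr)2, THF, −78 °C) is added to F2 and the aldolate is silylated in the flask with Me3SiCl to give (1Z,9E)-1,10-diiodo-5,9-dimethyl-2-(propan-2-yl)-5-(trimethylsilyloxy)deca-1,9-dien-3-one F5. Intramolecular reductive coupling of the two alkenyl iodides with zerovalent nickel (Ni(PPh3)4 made from NiCl2(PPh3)2 and Zn, DMF, 50 °C) should close the ring at C3–C4 with retention at both alkenes and give 11.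

2. Step 7.
- What may go wrong: incomplete reagent control in the mismatched enantiomer of 11 would form the enantiomer of 12, which cannot be separated and lowers the enantiomeric purity; the cyclic cis-dienone may also valence-isomerise before it is reduced.
- Fallback (sets out from 10, returns at 15): Narasaka–Prasad reduction of 10 (Et2BOMe, NaBH4, THF–MeOH, −78 °C) should give, through the boron chelate, the racemic syn-diol (1RS,2Z,4E,9RS)-5,9-dimethyl-2-(propan-2-yl)cyclodeca-2,4-diene-1,9-diol F6. Acylation of its secondary hydroxyl with (1S)-camphanic chloride (pyridine, 4-(dimethylamino)pyridine) gives two diastereomeric esters, from which (1S,2Z,4E,9S)-9-hydroxy-5,9-dimethyl-2-(propan-2-yl)cyclodeca-2,4-dien-1-yl (1S,4R)-4,7,7-trimethyl-3-oxo-2-oxabicyclo[2.2.1]heptane-1-carboxylate F7 is isolated by chromatography or crystallisation. Methanolysis (K2CO3, MeOH) frees (1S,2Z,4E,9S)-5,9-dimethyl-2-(propan-2-yl)cyclodeca-2,4-diene-1,9-diol F8. Acylation with 13 as in step 8 gives (1S,2Z,4E,9S)-9-hydroxy-5,9-dimethyl-2-(propan-2-yl)cyclodeca-2,4-dien-1-yl 4-acetoxybenzoate F9, and the conditions of step 9 give 15.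

3. Step 2.
- What may go wrong: protonolysis of the alkenylalane by hydroxyl groups that are not fully metalated, slow transmetalation in the presence of the dialkoxide partner, or erosion of alkene geometry.
- Fallback (sets out from 3 and 4, returns at 6): ketalisation of 3 (2,2-dimethoxypropane, pyridinium p-toluenesulfonate) gives 4-[(1Z)-2-iodo-1-(propan-2-yl)ethenyl]-2,2-dimethyl-1,3-dioxolane F10. Carboalumination of 4 as in step 2 and quenching of the alane with 2-methoxy-4,4,5,5-tetramethyl-1,3,2-dioxaborolane gives the isolable boronate (6E)-6-methyl-7-(4,4,5,5-tetramethyl-1,3,2-dioxaborolan-2-yl)hept-6-en-2-ol F11. Suzuki–Miyaura coupling (PdCl2(dppf), dppf = 1,1'-bis(diphenylphosphino)ferrocene, aqueous K3PO4, THF, 50 °C) gives (6E,8Z)-9-(2,2-dimethyl-1,3-dioxolan-4-yl)-6,10-dimethylundeca-6,8-dien-2-ol F12, and aqueous acetic acid removes the acetonide and returns 6.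

Further compounds
F1 | step 5 | (6E)-7-iodo-6-methylhept-6-en-2-ol | C/C(=C\I)CCCC(C)O
F2 | step 5 | (6E)-7-iodo-6-methylhept-6-en-2-one | C/C(=C\I)CCCC(C)=O
F3 | step 5 | (3Z)-4-iodo-3-(propan-2-yl)but-3-en-2-ol | CC(O)/C(=C\I)C(C)C
F4 | step 5 | (3Z)-4-iodo-3-(propan-2-yl)but-3-en-2-one | CC(=O)/C(=C\I)C(C)C
F5 | step 5 | (1Z,9E)-1,10-diiodo-5,9-dimethyl-2-(propan-2-yl)-5-(trimethylsilyloxy)deca-1,9-dien-3-one (racemic) | C/C(=C\I)CCCC(C)(O[Si](C)(C)C)CC(=O)/C(=C\I)C(C)C
F6 | step 7 | (1RS,2Z,4E,9RS)-5,9-dimethyl-2-(propan-2-yl)cyclodeca-2,4-diene-1,9-diol (racemic syn-diol, both enantiomers written) | C/C1=C\C=C(\C(C)C)[C@@H](O)C[C@@](C)(O)CCC1.C/C1=C\C=C(\C(C)C)[C@H](O)C[C@](C)(O)CCC1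
F7 | step 7 | (1S,2Z,4E,9S)-9-hydroxy-5,9-dimethyl-2-(propan-2-yl)cyclodeca-2,4-dien-1-yl (1S,4R)-4,7,7-trimethyl-3-oxo-2-oxabicyclo[2.2.1]heptane-1-carboxylate | C/C1=C\C=C(\C(C)C)[C@@H](OC(=O)[C@@]23CC[C@@](C)(C(=O)O2)C3(C)C)C[C@@](C)(O)CCC1
F8 | step 7 | (1S,2Z,4E,9S)-5,9-dimethyl-2-(propan-2-yl)cyclodeca-2,4-diene-1,9-diol | C/C1=C\C=C(\C(C)C)[C@@H](O)C[C@@](C)(O)CCC1
F9 | step 7 | (1S,2Z,4E,9S)-9-hydroxy-5,9-dimethyl-2-(propan-2-yl)cyclodeca-2,4-dien-1-yl 4-acetoxybenzoate | C/C1=C\C=C(\C(C)C)[C@@H](OC(=O)c2ccc(OC(C)=O)cc2)C[C@@](C)(O)CCC1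
F10 | step 2 | 4-[(1Z)-2-iodo-1-(propan-2-yl)ethenyl]-2,2-dimethyl-1,3-dioxolane (racemic) | CC1(C)OCC(O1)/C(=C\I)C(C)C
F11 | step 2 | (6E)-6-methyl-7-(4,4,5,5-tetramethyl-1,3,2-dioxaborolan-2-yl)hept-6-en-2-ol | C/C(=C\B1OC(C)(C)C(C)(C)O1)CCCC(C)O
F12 | step 2 | (6E,8Z)-9-(2,2-dimethyl-1,3-dioxolan-4-yl)-6,10-dimethylundeca-6,8-dien-2-ol | C/C(=C\C=C(\C(C)C)C1COC(C)(C)O1)CCCC(C)O
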